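The lactone ring (C1–C5, O5) carries the C2 methyl, the C3 oxygen, the C4 methyl and the C5–C6 bond on one face, which is the substitution pattern of cis-diequatorial 2,4-dimethyl-8-oxabicyclo[3.2.1]oct-6-en-3-one. The route therefore disconnects C1–C2 and C4–C5: a (4+3) cycloaddition of furan with the oxyallyl cation from 2,4-dibromopentan-3-one forms both bonds, two rings and four stereocentres in one operation from two purchased reagents. The bridging oxygen becomes O5, the ketone C3 and the etheno bridge C6/C7. Baeyer–Villiger cleavage of C7–C1 and a carbenoid O–H insertion from the C4 hydroxyl then assemble the pyran ring.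

Key step: step 1

Numbering: target numbering is used for all intermediates (lactone ring O5–C1(=O)–C2–C3–C4–C5; pyran ring O8–C8–C7–C6–C5–C4; C9 is the methyl on C8). In the bicycles C1 and C5 are the bridgeheads, O5 the bridging oxygen and C6=C7 the etheno bridge, with C6 on C5.

Assumption: the (S,S)-amide in step 2 and (+)-Ipc2BH in step 6 are chosen by analogy with the known sense for 4-tert-butylcyclohexanone and norbornene; if either sense proves opposite, the commercially available antipode is used.

Step 1
Reactants: 1 furan; 2 2,4-dibromopentan-3-one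
Product: 4 meso-2,4-dimethyl-8-oxabicyclo[3.2.1]oct-6-en-3-one (both methyls equatorial), via zinc oxyallyl cation 3 (not isolated)
Conditions: Zn–Cu couple, furan (excess), DME, −10 °C → rt
Reagents that add atoms: none
Why: Zinc removes both bromides from 2 to give the zinc-bound 1,3-dimethyl-2-oxyallyl cation 3, whose 2π allyl unit adds to the 4π diene of furan in a concerted but asynchronous (4+3) cycloaddition, the known oxyallyl–furan cycloaddition of α,α'-dihalo ketones. Both rings arise from the same two C–C bonds (C1–C2 and C4–C5): the seven-membered carbocycle closes by (4+3) annulation across furan C2/C5, and the furan oxygen thereby becomes the one-atom bridge of the six-membered tetrahydropyranone, the future lactone ring. C1 and C5 are fixed by suprafacial bonding to one face of furan; C2 and C4 are fixed by the W geometry of the cation together with the compact (boat-like) transition state. The step needs compact over extended approach and a W over a sickle cation. The covalent zinc–oxygen bond tames the cation and keeps both methyls Z to oxygen, which should favour the cis-diequatorial meso adduct; minor isomers are removed by chromatography or crystallisation.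

Step 2
Reactants: 4 meso cycloadduct
Product: 5 C3=C4 trimethylsilyl enol ether of 4 (single enantiomer; C2 methyl equatorial)
Conditions: LiN[(S)-CH(Me)Ph]2 (from the (S,S)-amine and n-BuLi), LiCl, Me3SiCl (internal quench), THF, −100 °C
Reagents that add atoms: chlorotrimethylsilane, C[Si](C)(C)Cl
Why: Enantioselective deprotonation by a C2-symmetric chiral lithium amide with in situ silyl trapping: the base should remove one of the two enantiotopic axial α-hydrogens of meso 4, which makes C4 the enol carbon and renders C1, C2 and C5 stereogenic in one enantiomeric series.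

Step 3
Reactants: 5 silyl enol ether
Product: 7 4-hydroxy ketone (C4 hydroxyl axial and anti to the etheno bridge; C4 methyl equatorial), via silyloxy ketone 6 (not isolated)
Conditions: mCPBA (1.0 equiv), hexane/CH2Cl2, −15 °C; then 1 M HCl, THF, 0 °C
Reagents that add atoms: 3-chloroperoxybenzoic acid, O=C(OO)c1cccc(Cl)c1
Why: Rubottom oxidation: the peracid should epoxidise the electron-rich enol ether (not the etheno bridge) from the face anti to the etheno bridge, silyl migration gives the α-silyloxy ketone, and hydrolysis leaves the C4 oxygen trans to the C5–C6 bond.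

Step 4
Reactants: 7 4-hydroxy ketone
Product: 8 3,4-trans-diol (C3 hydroxyl axial, cis to both methyls and syn to the etheno bridge)
Conditions: Me4NBH(OAc)3, AcOH/MeCN, −30 → −10 °C
Reagents that add atoms: none
Why: Hydroxyl-directed reduction: the C4-bound acetoxyborohydride delivers hydride to the same face of the C3 carbonyl, which is also the sterically open equatorial trajectory, so the C3 hydroxyl should end up trans to the C4 hydroxyl and cis to the methyls.

Step 5
Reactants: 8 diol
Product: 9 3-O-benzyl ether of 8 (tertiary C4 hydroxyl free)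
Conditions: NaH (1.1 equiv), BnBr, Bu4NI (cat.), THF, 0 °C → rt
Reagents that add atoms: benzyl bromide, BrCc1ccccc1
Why: Williamson etherification: the secondary alkoxide should be alkylated much faster than the tertiary one, and the benzyl ether survives the strong bases used later and is removed together with the benzyl ester in step 14.

Step 6
Reactants: 9 benzyl ether
Product: 11 exo C7 alcohol (hydroxyl on the bridge carbon bonded to C1), via C7 dialkylborane 10 (not isolated)
Conditions: (+)-Ipc2BH (pre-formed from (−)-α-pinene), THF, −25 °C; then NaOH, H2O2, 0 °C → rt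
Reagents that add atoms: hydrogen peroxide, OO
Why: Reagent-controlled asymmetric hydroboration–oxidation: borane adds to the exo face, and because the two alkene carbons of 9 are pseudo-enantiotopic the chiral dialkylborane should place boron on C7, remote from C4, while any minor enantiomer of 9 is diverted to the separable regioisomer.

Step 7
Reactants: 11 exo C7 alcohol
Product: 12 C7 ketone
Conditions: Dess–Martin periodinane, CH2Cl2, rt
Reagents that add atoms: none
Why: Dess–Martin oxidation of the only secondary alcohol; the tertiary alcohol, the benzyl ether and the bridging ether are inert, and the C7 stereocentre is erased on purpose.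

Step 8
Reactants: 12 C7 ketone
Product: 13 acyl-acetal lactone (2,9-dioxabicyclo[3.3.1]nonan-3-one; oxygen inserted between C7 and C1)
Conditions: mCPBA, CH2Cl2, 0 °C → rt
Reagents that add atoms: 3-chloroperoxybenzoic acid, O=C(OO)c1cccc(Cl)c1
Why: Baeyer–Villiger oxidation: the α-oxygenated bridgehead C1 should migrate in preference to the C6 methylene with retention, which cuts C7–C1 and raises C1 to the acetal level of the future lactone carbonyl.

Step 9
Reactants: 13 acyl-acetal lactone
Product: 15 6-exo-methyl lactone, via dilithium enolate 14 (not isolated)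
Conditions: LiN(SiMe3)2 (2.2 equiv), THF, −78 °C; MeI, −78 → −40 °C
Reagents that add atoms: iodomethane, CI
Why: Lactone enolate alkylation at the only enolisable carbon: iodomethane should enter from the convex face of the bicyclic lactone, giving one C6 epimer whose configuration is reset under thermodynamic control in step 14.

Step 10
Reactants: 15 6-methyl lactone
Product: 16 benzyl 2-diazo-3-oxo ester with C1 as the six-membered lactol (anomer mixture)
Conditions: benzyl diazoacetate, LiN(i-Pr)2 (3 equiv each), THF, −78 °C; then 15; AcOH quench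
Reagents that add atoms: benzyl diazoacetate, [N-]=[N+]=CC(=O)OCc1ccccc1
Why: Claisen-type C-acylation of a lithiated diazoacetate by a lactone: the acyl acetal is an activated ester whose leaving group is the C1 lactolate, so a single addition should stop at the diazo keto ester and release C1 as the cyclic lactol.

Step 11
Reactants: 16 diazo keto ester lactol
Product: 17 diazo keto ester δ-lactone (target lactone ring with C2 methyl, C3 benzyloxy, C4 methyl and free C4 hydroxyl)
Conditions: Dess–Martin periodinane, CH2Cl2, rt
Reagents that add atoms: none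
Why: Lactol-to-lactone oxidation with Dess–Martin periodinane, a reagent type known to tolerate acceptor-substituted diazo compounds; the tertiary alcohol cannot be oxidised.

Step 12
Reactants: 17 diazo keto ester lactone
Product: 18 benzyl 3-oxopyran-2-carboxylate trans-fused to the lactone (O8–C8 bond formed; C8 epimers/enol)
Conditions: Rh2(OAc)4 (2 mol %), benzene, 80 °C
Reagents that add atoms: none
Why: Dirhodium-catalysed intramolecular O–H insertion of an α-diazo-β-keto ester: the carbenoid at C8 should be captured by the C4 hydroxyl through a six-membered oxonium ylide and proton shift, closing the pyran-3-one while C8 stays enolisable.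

Step 13
Reactants: 18 bicyclic β-keto ester
Product: 19 C8-methylated β-keto ester (C8 epimers)
Conditions: K2CO3, MeI, acetone, rt
Reagents that add atoms: iodomethane, CI
Why: C-alkylation of a cyclic β-keto ester under mild carbonate conditions that do not enolise the lactone; the quaternary C8 configuration is irrelevant because the ester is removed next.

Step 14
Reactants: 19 C8-methylated β-keto ester
Product: 22 3-hydroxy keto lactone with equatorial C6 and C8 methyls, via β-keto acid 20 (not isolated), via C6-epimeric ketone 21 (not isolated)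
Conditions: H2 (1 atm), Pd(OH)2/C, EtOAc, rt; then TsOH·H2O (10 mol %), toluene, 45 °C
Reagents that add atoms: none
Why: Hydrogenolysis frees the C3 hydroxyl and the β-keto acid, which decarboxylates on warming; acid-catalysed enolisation should then equilibrate C6 and C8 to the diequatorial ketone, because an axial methyl at either carbon would be syn-diaxial to the angular C4 methyl of the trans-fused bicycle.

Step 15
Reactants: 22 3-hydroxy keto lactone
Product: 23 3-O-acetyl keto lactone
Conditions: Ac2O, pyridine, DMAP (cat.), CH2Cl2, rt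
Reagents that add atoms: acetic anhydride, CC(=O)OC(C)=O
Why: Nucleophile-catalysed acetylation of the only hydroxyl; doing it while C7 is still a ketone avoids having to distinguish two secondary alcohols.

Step 16
Reactants: 23 keto lactone acetate
Product: 24 C7 alcohol (hydroxyl equatorial, trans to both neighbouring methyls)
Conditions: NaBH4, CeCl3·7H2O, MeOH, −78 °C
Reagents that add atoms: none
Why: Luche-type borohydride reduction: hydride should attack the chair ketone axially from the face bearing only the axial C5 hydrogen, away from the axial C4 methyl, giving the equatorial C7 hydroxyl, while acetate and lactone are untouched at low temperature.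

Step 17
Reactants: 25 heptanal
Product: 26 (±)-non-1-yn-3-ol
Conditions: HC≡CMgBr, THF, 0 °C; then H2O
Reagents that add atoms: ethynylmagnesium bromide, C#C[Mg]Br
Why: Grignard addition of an acetylide to an aldehyde; the racemic carbinol centre is oxidised away in step 22.

Step 18
Reactants: 26 (±)-non-1-yn-3-ol
Product: 27 (±)-3-(tert-butyldimethylsilyloxy)non-1-yne
Conditions: t-BuMe2SiCl, imidazole, DMF, rt
Reagents that add atoms: tert-butyldimethylsilyl chloride, CC(C)(C)[Si](C)(C)Cl
Why: Standard silylation of a secondary alcohol, giving an ether stable to the acetylide and to the coupling.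

Step 19
Reactants: 27 silyl ether
Product: 29 (±)-4-(tert-butyldimethylsilyloxy)dec-2-ynoic acid, via lithium acetylide 28 (not isolated)
Conditions: n-BuLi, THF, −78 °C; CO2; then cold 1 M HCl
Reagents that add atoms: carbon dioxide, O=C=O
Why: Deprotonation of the terminal alkyne and carboxylation of the lithium acetylide, a routine synthesis of 2-alkynoic acids.

Step 20
Reactants: 24 C7 alcohol; 29 silyloxy ynoic acid
Product: 30 C7 4-(silyloxy)dec-2-ynoate ester (two epimers at the side-chain carbinol)
Conditions: DCC, DMAP (cat.), CH2Cl2, 0 °C → rt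
Reagents that add atoms: none
Why: Steglich esterification: the linear alkynoic O-acylisourea is unhindered enough to acylate the flanked equatorial C7 hydroxyl, and the alkyne is not yet activated by a ketone, so conjugate addition of the catalyst should be avoided.

Step 21
Reactants: 30 silyloxy ynoate ester
Product: 31 C7 4-hydroxydec-2-ynoate ester
Conditions: HF·pyridine, THF/pyridine, 0 °C → rt
Reagents that add atoms: none
Why: Fluoride-mediated desilylation under buffered conditions that spare acetate, lactone and ynoate; a propargylic alcohol cannot lactonise onto the ester across the linear alkyne.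

Step 22
Reactants: 31 hydroxy ynoate ester
Product: 32 C7 4-oxodec-2-ynoate ester
Conditions: Dess–Martin periodinane, CH2Cl2, rt
Reagents that add atoms: none
Why: Dess–Martin oxidation of the propargylic alcohol, which converges both carbinol epimers to one ynone.

Step 23
Reactants: 32 ynone ester
Product: 33 botcinin J
Conditions: H2 (1 atm), Lindlar catalyst (Pd/CaCO3 poisoned with Pb(OAc)2), quinoline, EtOAc, 0 °C, stopped after one equivalent
Reagents that add atoms: none
Why: Lindlar semi-hydrogenation: syn delivery of hydrogen on poisoned palladium should give the Z-alkene, and running it as the last, neutral step keeps the isomerisation-prone Z-4-oxo-2-enoate away from bases and nucleophiles.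

Compound list
1 | furan | c1ccoc1 | starting material
2 | 2,4-dibromopentan-3-one (diastereomer mixture) | CC(Br)C(=O)C(C)Br | starting material
3 | W-shaped zinc oxyallyl cation (1,3-dimethyl-2-(bromozincoxy)allyl cation) | C/C=C(\O[Zn]Br)[CH+]C | intermediate
4 | meso-2,4-dimethyl-8-oxabicyclo[3.2.1]oct-6-en-3-one, cis-diequatorial methyls | C[C@@H]1C(=O)[C@H](C)[C@@H]2C=C[C@H]1O2 | intermediate
5 | C3=C4 trimethylsilyl enol ether of 4 | C[C@@H]1C(O[Si](C)(C)C)=C(C)[C@@H]2C=C[C@H]1O2 | intermediate
6 | 4-(trimethylsilyloxy) ketone, silyloxy axial | C[C@@H]1C(=O)[C@@](C)(O[Si](C)(C)C)[C@@H]2C=C[C@H]1O2 | intermediate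
7 | 4-hydroxy-2,4-dimethyl-8-oxabicyclo[3.2.1]oct-6-en-3-one, C4 hydroxyl axial and anti to the etheno bridge | C[C@@H]1C(=O)[C@@](C)(O)[C@@H]2C=C[C@H]1O2 | intermediate
8 | 3,4-trans-diol, C3 hydroxyl cis to both methyls | C[C@@H]1[C@H](O)[C@@](C)(O)[C@@H]2C=C[C@H]1O2 | intermediate
9 | 3-O-benzyl ether of 8 | C[C@@H]1[C@H](OCc3ccccc3)[C@@](C)(O)[C@@H]2C=C[C@H]1O2 | intermediate
10 | exo C7 diisopinocampheylborane adduct of 9 | C[C@@H]1[C@H](OCc3ccccc3)[C@@](C)(O)[C@@H]2C[C@@H](B([C@H]4C[C@H]5C[C@@H]([C@@H]4C)C5(C)C)[C@H]4C[C@H]5C[C@@H]([C@@H]4C)C5(C)C)[C@H]1O2 | intermediate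
11 | exo C7 alcohol | C[C@@H]1[C@H](OCc3ccccc3)[C@@](C)(O)[C@@H]2C[C@@H](O)[C@H]1O2 | intermediate
12 | C7 ketone | C[C@@H]1[C@H](OCc3ccccc3)[C@@](C)(O)[C@@H]2CC(=O)[C@H]1O2 | intermediate
13 | acyl-acetal lactone (2,9-dioxabicyclo[3.3.1]nonan-3-one) | C[C@@H]1[C@H](OCc3ccccc3)[C@@](C)(O)[C@@H]2CC(=O)O[C@H]1O2 | intermediate
14 | dilithium alkoxide–enolate of 13 | C[C@@H]1[C@H](OCc3ccccc3)[C@@](C)(O[Li])[C@@H]2C=C(O[Li])O[C@H]1O2 | intermediate
15 | 6-exo-methyl acyl-acetal lactone | C[C@@H]1[C@H](OCc3ccccc3)[C@@](C)(O)[C@@H]2[C@@H](C)C(=O)O[C@H]1O2 | intermediate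
16 | benzyl 2-diazo-3-oxo ester, C1 lactol (anomers) | C[C@@H]1[C@H](OCc3ccccc3)[C@@](C)(O)[C@@H](OC1O)[C@@H](C)C(=O)C(=[N+]=[N-])C(=O)OCc1ccccc1 | intermediate
17 | benzyl 2-diazo-3-oxo ester, δ-lactone | C[C@@H]1[C@H](OCc3ccccc3)[C@@](C)(O)[C@@H](OC1=O)[C@@H](C)C(=O)C(=[N+]=[N-])C(=O)OCc1ccccc1 | intermediate
18 | benzyl 3-oxopyran-2-carboxylate fused to the lactone (C8 epimers) | O=C1[C@H](C)[C@@H]2OC(=O)[C@H](C)[C@H](OCc3ccccc3)[C@@]2(C)OC1C(=O)OCc1ccccc1 | intermediate
19 | C8-methylated β-keto ester (C8 epimers) | O=C1[C@H](C)[C@@H]2OC(=O)[C@H](C)[C@H](OCc3ccccc3)[C@@]2(C)OC1(C)C(=O)OCc1ccccc1 | intermediate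
20 | 3-hydroxy β-keto acid | O=C1[C@H](C)[C@@H]2OC(=O)[C@H](C)[C@H](O)[C@@]2(C)OC1(C)C(=O)O | intermediate
21 | C6-epimeric (axial methyl) 3-hydroxy keto lactone, C8 epimers | O=C1[C@H](C)[C@@H]2OC(=O)[C@H](C)[C@H](O)[C@@]2(C)OC1C | intermediate
22 | 3-hydroxy keto lactone, C6 and C8 methyls equatorial | O=C1[C@@H](C)[C@@H]2OC(=O)[C@H](C)[C@H](O)[C@@]2(C)O[C@H]1C | intermediate
23 | 3-O-acetyl keto lactone | O=C1[C@@H](C)[C@@H]2OC(=O)[C@H](C)[C@H](OC(C)=O)[C@@]2(C)O[C@H]1C | intermediate
24 | 3-O-acetyl C7 alcohol (equatorial hydroxyl) | O[C@@H]1[C@@H](C)[C@@H]2OC(=O)[C@H](C)[C@H](OC(C)=O)[C@@]2(C)O[C@H]1C | intermediate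
25 | heptanal | CCCCCCC=O | starting material
26 | (±)-non-1-yn-3-ol | CCCCCCC(O)C#C | intermediate
27 | (±)-3-(tert-butyldimethylsilyloxy)non-1-yne | CCCCCCC(O[Si](C)(C)C(C)(C)C)C#C | intermediate
28 | lithium acetylide of 27 | CCCCCCC(O[Si](C)(C)C(C)(C)C)C#C[Li] | intermediate
29 | (±)-4-(tert-butyldimethylsilyloxy)dec-2-ynoic acid | CCCCCCC(O[Si](C)(C)C(C)(C)C)C#CC(=O)O | intermediate
30 | C7 4-(tert-butyldimethylsilyloxy)dec-2-ynoate ester | CCCCCCC(O[Si](C)(C)C(C)(C)C)C#CC(=O)O[C@@H]1[C@@H](C)[C@@H]2OC(=O)[C@H](C)[C@H](OC(C)=O)[C@@]2(C)O[C@H]1C | intermediate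
31 | C7 4-hydroxydec-2-ynoate ester | CCCCCCC(O)C#CC(=O)O[C@@H]1[C@@H](C)[C@@H]2OC(=O)[C@H](C)[C@H](OC(C)=O)[C@@]2(C)O[C@H]1C | intermediate
32 | C7 4-oxodec-2-ynoate ester | CCCCCCC(=O)C#CC(=O)O[C@@H]1[C@@H](C)[C@@H]2OC(=O)[C@H](C)[C@H](OC(C)=O)[C@@]2(C)O[C@H]1C | intermediate
33 | botcinin J | CCCCCCC(=O)/C=C\C(=O)O[C@@H]1[C@@H](C)[C@@H]2OC(=O)[C@H](C)[C@H](OC(C)=O)[C@@]2(C)O[C@H]1C | target

Total step count: 23. Longest linear sequence: 20 steps (steps 1–16 and 20–23); the side-chain acid takes 3 steps (17–19).

Steps most likely to fail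

Step 10. The lithiated diazoacetate may deprotonate the α-branched lactone instead of adding to it, or the released lactolate may open to the aldehyde and take up a second equivalent. The fallback sets out from 15 and uses a Claisen condensation with the lithium enolate of benzyl acetate (LiN(i-Pr)2, THF, −78 °C), which should give the benzyl β-keto ester lactol F1; its acidic methylene protonates the lactolate in the flask and stops further addition. Regitz diazo transfer (4-acetamidobenzenesulfonyl azide, Et3N, MeCN) then converts F1 into 16, where the route is rejoined.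

Step 14. While the ketone is being equilibrated, its enol may expel the lactone carboxylate across C5–C6 (β-acyloxy ketone elimination), or epimerisation at C6 may stay incomplete. The fallback sets out from 16 and keeps C1 at the acetal level so that the ketone carries only a poor β-alkoxy leaving group. MeOH with pyridinium p-toluenesulfonate gives the methyl acetal diazo keto ester F2. Rh2(OAc)4 closes the pyranone acetal F3, and K2CO3/MeI gives the C8-methylated β-keto ester acetal F4. Hydrogenolysis (H2, Pd(OH)2/C), decarboxylation and base equilibration (K2CO3, MeOH) give the diequatorial hydroxy ketone acetal F5, and Ac2O/pyridine gives the acetate acetal F6. Jones oxidation (CrO3, H2SO4, acetone) converts the methyl acetal into the lactone and returns to the route at 23.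

Step 23. Hydrogen uptake may run on to the saturated keto ester, or the Z-alkene may isomerise to E on the catalyst. The fallback sets out from 30 and reduces the alkyne before it is activated by the ketone. Lindlar semi-hydrogenation of the silyloxy ynoate gives the Z-silyloxy enoate F7, and HF·pyridine gives the Z-4-hydroxy enoate F8. F8 is oxidised at once with Dess–Martin periodinane, before it can lactonise, to give 33.

Further compounds
F1 | step 10 | benzyl 3-oxo ester (β-keto ester), C1 lactol | C[C@@H]1[C@H](OCc3ccccc3)[C@@](C)(O)[C@@H](OC1O)[C@@H](C)C(=O)CC(=O)OCc1ccccc1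
F2 | step 14 | benzyl 2-diazo-3-oxo ester, C1 methyl acetal | C[C@@H]1[C@H](OCc3ccccc3)[C@@](C)(O)[C@@H](OC1OC)[C@@H](C)C(=O)C(=[N+]=[N-])C(=O)OCc1ccccc1
F3 | step 14 | benzyl 3-oxopyran-2-carboxylate, C1 methyl acetal | O=C1[C@H](C)[C@@H]2OC(OC)[C@H](C)[C@H](OCc3ccccc3)[C@@]2(C)OC1C(=O)OCc1ccccc1
F4 | step 14 | C8-methylated β-keto ester, C1 methyl acetal | O=C1[C@H](C)[C@@H]2OC(OC)[C@H](C)[C@H](OCc3ccccc3)[C@@]2(C)OC1(C)C(=O)OCc1ccccc1
F5 | step 14 | 3-hydroxy ketone with equatorial C6 and C8 methyls, C1 methyl acetal | O=C1[C@@H](C)[C@@H]2OC(OC)[C@H](C)[C@H](O)[C@@]2(C)O[C@H]1C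
F6 | step 14 | 3-O-acetyl ketone, C1 methyl acetal | O=C1[C@@H](C)[C@@H]2OC(OC)[C@H](C)[C@H](OC(C)=O)[C@@]2(C)O[C@H]1C
F7 | step 23 | C7 (Z)-4-(tert-butyldimethylsilyloxy)dec-2-enoate ester | CCCCCCC(O[Si](C)(C)C(C)(C)C)/C=C\C(=O)O[C@@H]1[C@@H](C)[C@@H]2OC(=O)[C@H](C)[C@H](OC(C)=O)[C@@]2(C)O[C@H]1C
F8 | step 23 | C7 (Z)-4-hydroxydec-2-enoate ester | CCCCCCC(O)/C=C\C(=O)O[C@@H]1[C@@H](C)[C@@H]2OC(=O)[C@H](C)[C@H](OC(C)=O)[C@@]2(C)O[C@H]1C
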